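0.797 is the number we begin with: at 90 °C, the constant with which coupling partner eats mono adduct, over the constant with which it makes mono adduct from substrate.

the same everywhere: substrate 0.050 M; solid reagent 0.0600 M; time 2.0 min

| run | temperature |
|---|---|
| teal | 90 °C |
| green | 65 °C |
| grey | 115 °C |

    substrate + coupling partner → mono adduct (k1 = 0.315 /M/s, Ea1 = 48.0 kJ/mol)
    substrate + coupling partner → other mono adduct (k2 = 0.0657 /M/s, Ea2 = 85.0 kJ/mol)
    coupling partner + mono adduct → bis adduct (k3 = 0.251 /M/s, Ea3 = 63.0 kJ/mol)
    coupling partner + other mono adduct → bis adduct (k4 = 0.802 /M/s, Ea4 = 65.0 kJ/mol)
    solid reagent ⇌ coupling partner, rate k5*(cs5 - [coupling partner]) while solid is left; crystals form when [coupling partner] > cs5 (cs5 = 22 mM, k5 = 0.0727 /s)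
    (constants at 90 °C)

- solid reagent is a solid; its amount is given per volume of the solution
- all constants are for 90 °C and move with temperature by the activation energies
- at the start none of the solid reagent is in solution

1. the flask that comes out highest in amount of mono adduct, in percent of the substrate charged, or "all alike" when all lie within 1.5 percentage points (teal / green / grey / all alike)
2. mono adduct at the end, in percent of the substrate charged, teal
3. mono adduct at the end, in percent of the substrate charged, green
4. mono adduct at the end, in percent of the substrate charged, grey

The making, side and eating steps all carry [coupling partner] as a factor, so it cancels when one rate is divided by another. Call m the making constant, a the sum of making and side constants, c the eating constant. Then mono adduct rises until [mono adduct]/[substrate] equals m/c, and in powers of ten the logarithm of the substrate share at that top is a/(a−c) times log(c/a).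

Each constant shifts by Ea/(2.3 R) decades per unit of reciprocal temperature. For grey, m = 0.877 /M/s, side 0.403 /M/s, c = 0.962 /M/s, so m has gained 0.445 decades. For green, m = 0.0972 /M/s, side 0.00820 /M/s, c = 0.0537 /M/s.

The top, m/c times that substrate share, is teal's 37.0%; we call it the ceiling, the intermediate's maximum yield at a given temperature. Green's is 45.8% and grey's 28.9%.

Can each flask get there? With partner held at solubility, the top needs ln(a/c)/((a−c) times solubility): 2.43 min for teal, 9.88 min for green, 0.680 min for grey, against 2.0 min. So teal and green stop on the way up, while grey arrives, having spent at most 0.0539 M of partner from a charge of 0.0600 M; that leaves at least 0.00610 M to stand dissolved. The formula m/(a−c) times (exp(−cx) − exp(−ax)), with x the level times the time, then gives teal 36.3% and green 20.8%. We commit to these, with grey at its ceiling.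

The weak link is the level. At the start dissolution outruns the drain even in grey, so partner stands near a share k/(k + a[substrate]) of solubility, with k the dissolution coefficient; with the charged substrate that is 0.793 in teal and 0.932 in green. Filling also costs about 13.8 s. Reforged, teal falls to 32.6% and green to 17.8%. By the same reckoning grey reaches its top at about 1.51 min.

The forecast names teal, with 33% for teal, 18% for green and 28.5% for grey, since mono adduct “peaks at the middle temperature”. Its teal lies 0.40 percentage points above ours, its green 0.20 points above ours, and its grey 0.40 points below our ceiling.

The simulation gives teal 33.1%, green 18.0%, grey 28.4%, so teal comes out highest, as forecast.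

Grey's 28.4% stands 0.50 points under its ceiling, and more time leaves it there, whereas teal ends 3.9 points under and green 28 points under, and these two stand higher when left ten times as long, teal at 35.7% and green at 45.1%. Now repeat grey at 140 °C. There m = 2.16 /M/s, side 1.98 /M/s, c = 3.14 /M/s, so the ceiling drops to 21.9%. That flask ends with 21.6% mono adduct and 25.8% substrate.

The rate constants are made up; the result is computed.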